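The sum of starting material, target and isomer of the product is the invariant we lean on. At the last readings of the epsilon, eta and delta runs it stands at 101%, 97.0% and 100% of the charge, so we follow the starting material and count both products together.

| setting | epsilon | eta | delta | flask |
|---|---|---|---|---|
| starting material | 0.10 M | 0.15 M | 0.20 M | 0.20 M |
| partner | 0.24 M | 0.24 M | 0.36 M | 0.240 M |
| remark | run made earlier | run made earlier | run made earlier |  |
| time |  |  |  | 25 min |

- epsilon (time / min: target / %, isomer of the product / %, starting material / %): 2.00: 5, 0, 98; 3.00: 4, 0, 96; 6.00: 6, 1, 89; 10.0: 12, 1, 86; 15.0: 18, 2, 79; 25.0: 26, 4, 71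
- eta (time / min: target / %, isomer of the product / %, starting material / %): 2.00: 1, 0, 100; 3.00: 2, 3, 97; 6.00: 9, 3, 91; 10.0: 12, 0, 84; 15.0: 19, 0, 81; 25.0: 26, 2, 69
- delta (time / min: target / %, isomer of the product / %, starting material / %): 2.00: 4, 1, 96; 6.00: 13, 1, 86; 12.0: 21, 0, 75; 20.0: 29, 1, 64; 25.0: 35, 5, 60

(each reading ± 1.5 percentage points)

- concentration of target at 25 min, in M
- concentration of isomer of the product at 25 min, in M

Our decision concerns the partner: is 0.240 M, less than delta's 0.36 M, enough for a stop at 25 min? We take one partner per starting material and use a pseudo-first-order exponent: rate constant times mean c(partner) times time, with exp of its negative as the fraction of starting material left. In delta, 60% left and a mean c(partner) of 0.320 M give a reading of 0.0639 M⁻¹ min⁻¹.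

For the flask we solve both ends and join them. With partner held at its charge, 31.8% reacts, so c(partner) ends near 0.176 M. The mean of the two ends gives the partner dose 0.332, hence 71.7% left and 0.0565 M of products together. We charge 0.240 M and accept that.

The forecast gives 0.051 M of target and 0.006 M of isomer of the product: “The isomer is small and noisy, at about 10% of the product formed”.

The flask gives 0.0493 M of target and 0.00538 M of isomer of the product.

    starting material + partner → target + by-product (k = 0.0660 M⁻¹ min⁻¹)
    target ⇌ isomer of the product (K = 0.420, k = 0.00890 min⁻¹)
    target + by-product → side product (k = 0.120 M⁻¹ min⁻¹)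

The flask's starting material stands at 71.0% at 25.0 min, against 71.7% from the dose of 0.332. A neighbouring flask is charged with 0.96 M of partner, all else unchanged. The same reckoning converts 78.4% at the charge, so c(partner) ends near 0.803 M. The neighbouring flask's dose is 1.41, which leaves 24.4%, and that flask gives 24.0% of starting material. That flask holds 0.113 M of target, 0.0148 M of isomer of the product, and side product at 12.3% of the starting material charged.

Readings and results come from a simulation for substances that don't exist, and the scatter is random.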